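The runs are calculated with constants of no real substance; noise was put on by code.

A small charge of starting complex, the 0.058 M of elm, showed me the ladder of times. At 25 °C complex with three exchanged stood at 10% of the charge at 1.04 d and fell after that, so it was a thin layer passing through. By that same reading complex with four exchanged had reached 40%, half of its last reading. That rung is shorter than the feed of 4.0 d. Ash at 10 °C, which also held more starting complex than elm, took between 3.85 and 5.77 times as long to get there. −5 °C lies as far below 10 °C as that lies below 25 °C, so I applied the lower factor once more and reckoned 15.4 d, longer than the feed. I therefore expected winter's cold feed to make little complex with four exchanged.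

| flask | starting complex | incoming ligand | temperature | remark | time |
|---|---|---|---|---|---|
| ash | 0.086 M | 0.43 M | 10 °C | run made earlier |  |
| elm | 0.058 M | 0.43 M | 25 °C | run made earlier |  |
| oak | 0.13 M | 0.43 M | 10 °C | run made earlier |  |
| alder | 0.086 M | 0.65 M | 25 °C | run made earlier |  |
| autumn | 0.086 M | 0.430 M (fed, over 4.0 d) | 25 °C | all else is in the flask from the start; the feed brings no volume worth counting | 6.0 d |
| dusk | 0.086 M (fed, over 4.0 d) | 0.430 M | 25 °C | all else is in the flask from the start; the feed brings no volume worth counting | 6.0 d |
| spring | 0.086 M | 0.430 M | 25 °C | everything together at the start | 6.0 d |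
| winter | 0.086 M | 0.430 M (fed, over 4.0 d) |  | the addition at −5 °C, then warmed to 25 °C; the feed brings no volume worth counting | 6.0 d |

| run | time / d | complex with three exchanged / % | complex with four exchanged / % |
|---|---|---|---|
| ash | 0.500 | 0 | 1 |
| ash | 1.25 | 6 | 4 |
| ash | 2.50 | 10 | 16 |
| ash | 4.00 | 12 | 32 |
| ash | 6.00 | 11 | 51 |
| ash | 8.00 | 8 | 60 |
| elm | 1.04 | 10 | 40 |
| elm | 2.08 | 7 | 73 |
| elm | 3.00 | 3 | 86 |
| elm | 4.00 | 0 | 89 |
| elm | 5.00 | 3 | 90 |
| elm | 6.00 | 0 | 90 |
| oak | 1.04 | 2 | 0 |
| oak | 1.67 | 5 | 4 |
| oak | 2.50 | 7 | 10 |
| oak | 4.00 | 10 | 21 |
| oak | 8.00 | 11 | 38 |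
| oak | 12.0 | 10 | 47 |
| alder | 1.25 | 6 | 68 |
| alder | 2.50 | 1 | 87 |
| alder | 4.00 | 4 | 93 |
| alder | 5.00 | 3 | 93 |
| alder | 6.00 | 2 | 93 |

(standard deviation of a reading: 1.5 percentage points)



* the flask that comes out highest in share of complex with three exchanged in complex with three exchanged plus complex with four exchanged, or "all alike" when all lie within 1.5 percentage points (autumn / dusk / spring / winter / all alike)
* share of complex with three exchanged in complex with three exchanged plus complex with four exchanged at the end, autumn
* share of complex with three exchanged in complex with three exchanged plus complex with four exchanged at the end, dusk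
* share of complex with three exchanged in complex with three exchanged plus complex with four exchanged at the end, spring
* share of complex with three exchanged in complex with three exchanged plus complex with four exchanged at the end, winter

So I gave each flask a contact time: the days at 25 °C with the charge together, a warm feed counting at 0.5 of its length and a cold feed not at all. Winter got 2.00 d, autumn and dusk 4.00 d, and spring 6.0 d. Then I computed just the small term, the share of complex with three exchanged, a selectivity at the stopping time, as a reading from the warm runs. Elm at 2.08 d gave 8.75% for winter, though elm held less starting complex than winter. Elm's 4.00 d reading, the match for autumn and dusk, was 0% with a scatter of 1.5 percentage points, so I took its 3.00 d reading instead, and that gave 3.37%. Alder at 6.00 d gave 2.11% for spring, though alder held more incoming ligand than spring.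

The forecast named winter, with 10% there, 7% for autumn, 7% for dusk and 2.5% for spring: “Winter barely reacts in the cold”. Its autumn figure stood above my 3.37%, but the order was the same as mine.

The flasks gave 10.8% in winter, 4.81% in autumn, 4.70% in dusk and 1.52% in spring, so winter came out highest.

    complex with one exchanged + incoming ligand → leaving ligand + complex with two exchanged (k = 0.486 M⁻¹ h⁻¹, Ea = 69.0 kJ mol⁻¹)
    complex with three exchanged + incoming ligand → over-reaction product (k = 0.0501 M⁻¹ h⁻¹, Ea = 66.0 kJ mol⁻¹)
    complex with three exchanged + incoming ligand → leaving ligand + complex with four exchanged (k = 0.742 M⁻¹ h⁻¹, Ea = 64.0 kJ mol⁻¹)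
    complex with two exchanged + incoming ligand → leaving ligand + complex with three exchanged (k = 0.178 M⁻¹ h⁻¹, Ea = 56.0 kJ mol⁻¹)
    starting complex + incoming ligand → leaving ligand + complex with one exchanged (k = 0.569 M⁻¹ h⁻¹, Ea = 61.0 kJ mol⁻¹)
    (constants at 25 °C)

Winter's contact time of 2.00 d had promised 8.75%, and winter gave 10.8%, 2 points higher. That share does not show the 27.0% of complex with two exchanged still in winter at 6.00 d, beside 7.24% of complex with three exchanged. Winter's contact time was shorter than those of the other flasks, and its share was higher than theirs. A neighbour flask, spring stopped at 40 h, has a contact time of those 40 h, which lies between elm's 1.04 d and 2.08 d. The same count therefore put its share between 8.75% and 20.0%, and that flask gave 14.8%.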